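**Retrosynthetic overview**
1. Target ⇒ last ring (cyclohexene, quaternary C8 and C9) by adding myrcene across the C8=C9 bond of a 6-5-6 hydroxyquinone aldehyde.
2. Hydroxyquinone aldehyde ⇒ 6-5-6 phenol with the aldehyde masked as a dimethyl acetal (one-pot phenol → hydroxy-p-quinone oxidation, then unmasking).
3. 6-5-6 core ⇒ 6-6-6 abietane: oxidative ring contraction (1,2-aryl shift of C8 from C7 to C6) of 6,7-dehydroferruginol methyl ether. This is the pivotal step; C7 is extruded as the formyl carbon.
4. Abietane ⇒ enantioselective polyene bicyclisation of an E-homogeranyl arene (rings A and B closed together onto the bought arene ring C).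
5. Polyene ⇒ new base-catalysed 1,4-hydrobenzylation of myrcene with 2-isopropyl-4-methylanisole; myrcene ⇐ chloroprene + homoprenyl bromide; arene ⇐ p-cresol + propan-2-ol. Ring order: C → A+B → B contracted 6→5 → cyclohexene.

Assumption: abietane numbering is used throughout (5α-H, 10β-CH3, formyl carbon C7 on C6, quinone carbons C8, C9, C11–C14), and the target is the enantiomer exactly as encoded in the given SMILES (natural 5S,10S series).

**Step 1**
Reactants: 1 chloroprene; 2 5-bromo-2-methylpent-2-ene
Product: 4 myrcene (7-methyl-3-methylideneocta-1,6-diene), via homoprenylmagnesium bromide 3 (not isolated)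
Conditions: Mg, THF, 35 °C; then chloroprene, NiCl2(dppp) (1 mol %), Et2O/THF, 0 °C → rt; distil
Reagents that add atoms: none
Why: Kumada coupling; Ni(0) inserts into the vinylic C–Cl bond of chloroprene and the primary homoallyl Grignard couples without touching the diene; no stereocentre is formed.

**Step 2**
Reactants: 5 p-cresol; 6 propan-2-ol
Product: 7 4-methyl-2-(propan-2-yl)phenol
Conditions: 80% H2SO4, 70 °C, twofold excess of p-cresol; distil (excess recovered)
Reagents that add atoms: none
Why: Friedel–Crafts alkylation; the 2-propyl cation attacks ortho to OH because the para position is blocked, and the excess of phenol suppresses 2,6-dialkylation.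

**Step 3**
Reactants: 7 4-methyl-2-(propan-2-yl)phenol
Product: 8 1-methoxy-4-methyl-2-(propan-2-yl)benzene
Conditions: MeI, K2CO3, acetone, reflux
Reagents that add atoms: iodomethane, CI
Why: Williamson ether synthesis; the methyl ether survives the superbase, Lewis acid and oxidants of steps 4–7.

**Step 4**
Reactants: 8 1-methoxy-4-methyl-2-(propan-2-yl)benzene; 4 myrcene
Product: 11 4-[(3E)-4,8-dimethylnona-3,7-dien-1-yl]-1-methoxy-2-(propan-2-yl)benzene, via benzylic potassium species 9 (not isolated), via allylpotassium adduct 10 (not isolated)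
Conditions: n-BuLi/KOt-Bu/2,2,6,6-tetramethylpiperidine (20 mol % each), THF, −78 → −30 °C, threefold excess of the arene (recovered by distillation); myrcene added slowly by syringe pump, −30 → 0 °C; NH4Cl (aq)
Reagents that add atoms: none
Why: Proposed new method: potassium-amide-relayed 1,4-hydrobenzylation of a 2-substituted 1,3-diene. K-TMP metalates the benzylic methyl of 8 (the thermodynamic site; ring anions funnel to it by TMP(H)-mediated anion migration). Benzylpotassium 9 adds to the unsubstituted vinyl terminus of 4, the site attacked in anionic diene polymerisation and in the lithium-amide hydroamination of myrcene, and gives 2-alkylallylpotassium 10 with its new chain endo (cis to the CH2K terminus, avoiding A1,2 strain). Proton transfer from TMP(H) or 8 to the CH2 terminus releases the E-trisubstituted alkene, which later dictates the trans C5/C10 fusion, and regenerates the base; slow addition of the diene into excess arene suppresses telomerisation. Closest known reaction types: alkali-metal-catalysed side-chain alkenylation of toluenes with butadiene or isoprene, and lithium-amide-catalysed 1,4-hydroamination of myrcene to N,N-diethylgeranylamine.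

**Step 5**
Reactants: 11 4-[(3E)-4,8-dimethylnona-3,7-dien-1-yl]-1-methoxy-2-(propan-2-yl)benzene
Product: 12 (+)-ferruginol methyl ether [(4bS,8aS)-3-methoxy-4b,8,8-trimethyl-2-(propan-2-yl)-4b,5,6,7,8,8a,9,10-octahydrophenanthrene; 5α-H; 10β-CH3]
Conditions: (R)-3,3′-Cl2-BINOL·SbCl5 (0.5 equiv; enantiomer chosen to give 4bS,8aS), CH2Cl2, −78 °C
Reagents that add atoms: none
Why: Enantioselective proton-initiated polyene cyclisation (chiral BINOL·Lewis acid Brønsted acid); face-selective protonation of the terminal alkene starts a chair–chair antiperiplanar bicyclisation of the E-alkene, ended by Friedel–Crafts attack at the arene carbon para to isopropyl, which sets C5 (H α) and C10 (CH3 β) trans in one event.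

**Step 6**
Reactants: 12 (+)-ferruginol methyl ether
Product: 13 6,7-dehydroferruginol methyl ether (12-methoxyabieta-6,8,11,13-tetraene; 5α-H; 10β-CH3)
Conditions: DDQ (1.3 equiv), 1,4-dioxane, 80 °C
Reagents that add atoms: none
Why: Benzylic dehydrogenation; DDQ abstracts hydride from C7 (para-methoxybenzylic) and the cation loses H-6 to give the conjugated styrene, leaving C5 and C10 untouched.

**Step 7**
Reactants: 13 6,7-dehydroferruginol methyl ether
Product: 14 9-(dimethoxymethyl)-3-methoxy-4b,8,8-trimethyl-2-(propan-2-yl)-4b,5,6,7,8,8a-hexahydro-9H-fluorene (4b-CH3 β; 8a-H α; 9-CH(OMe)2 α = cis to 8a-H)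
Conditions: PhI(OH)OTs (1.2 equiv), MeOH/HC(OMe)3 (4:1), 0 °C → rt
Reagents that add atoms: methanol (two molecules), CO
Why: Iodine(III)-mediated oxidative ring contraction of a 1,2-dihydronaphthalene (1,2-aryl shift, semipinacol type); the iodane adds to C6 from the α-face (anti to the axial C10 methyl) with MeOH capture at C7, then aryl carbon C8 migrates from C7 to C6 antiperiplanar to the equatorial C6–I bond as PhI leaves and MeOH traps the oxocarbenium, so inversion at C6 places the acetal carbon α (trans to C4).

**Step 8**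
Reactants: 14 ring-contracted methyl ether acetal
Product: 15 9-(dimethoxymethyl)-4b,8,8-trimethyl-2-(propan-2-yl)-4b,5,6,7,8,8a-hexahydro-9H-fluoren-3-ol (configuration as in 14)
Conditions: NaSEt (5 equiv), DMF, 130 °C; NH4Cl (aq)
Reagents that add atoms: none
Why: SN2 O-demethylation of the aryl methyl ether by thiolate; the dimethyl acetal is inert to this non-acidic nucleophile, so the aldehyde stays masked.

**Step 9**
Reactants: 15 phenol acetal
Product: 20 3-hydroxy-4b,8,8-trimethyl-1,4-dioxo-2-(propan-2-yl)-4,4b,5,6,7,8,8a,9-octahydro-1H-fluorene-9-carbaldehyde (4b-CH3 β; 8a-H α; 9-CHO α), via o-quinone acetal 16 (not isolated), via arylthio catechol acetal 17 (not isolated), via arylthio o-quinone acetal 18 (not isolated), via hydroxyquinone acetal 19 (not isolated)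
Conditions: IBX (1.1 equiv), DMF, 23 °C; C6F5SH (1.05 equiv); IBX (1.2 equiv); then 1 M NaOH, THF/H2O, 0 °C (Ar); then 2 M HCl, THF, 23 °C; crude 20 used at once
Reagents that add atoms: IBX, O=C1OI(=O)(O)c2ccccc12; sodium hydroxide, [Na+].[OH-]; water, O
Why: IBX ortho-oxygenation of the phenol at free C11 gives the o-quinone, thiol 1,4-addition at C14 and reoxidation install a leaving group, hydroxide addition–elimination and tautomerisation give the 12-hydroxy-11,14-quinone, and the acidic finish hydrolyses the acetal; the formyl group stays in its more stable α orientation (trans to quaternary C4) and C5, C10 are unchanged.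

**Step 10**
Reactants: 20 hydroxyquinone aldehyde; 4 myrcene
Product: 21 target CNP0239256.1 (cyclohexene ring cis-fused on the α-face at C8/C9; 5α-H; 10β-CH3; 6α-CHO)
Conditions: Eu(fod)3 (0.3 equiv), CH2Cl2, 35 °C, 48 h, tenfold excess of myrcene
Reagents that add atoms: none
Why: Lewis-acid-promoted intermolecular Diels–Alder reaction; the lanthanide is expected to bridge the formyl oxygen and the more basic C14 carbonyl, making C9 the electrophilic terminus so the more nucleophilic diene CH2 (on the substituted carbon) bonds to C9, and the diene adds to the α-face anti to the axial C10 methyl, setting quaternary C8 and C9 cis in one step.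

**Compound list**
1 | chloroprene (2-chlorobuta-1,3-diene) | C=CC(Cl)=C | starting material
2 | 5-bromo-2-methylpent-2-ene | CC(C)=CCCBr | starting material
3 | (4-methylpent-3-en-1-yl)magnesium bromide | CC(C)=CCC[Mg]Br | intermediate (not isolated)
4 | myrcene (7-methyl-3-methylideneocta-1,6-diene) | C=CC(=C)CCC=C(C)C | intermediate
5 | p-cresol (4-methylphenol) | Cc1ccc(O)cc1 | starting material
6 | propan-2-ol | CC(C)O | starting material
7 | 4-methyl-2-(propan-2-yl)phenol | Cc1ccc(O)c(C(C)C)c1 | intermediate
8 | 1-methoxy-4-methyl-2-(propan-2-yl)benzene | COc1ccc(C)cc1C(C)C | intermediate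
9 | [4-methoxy-3-(propan-2-yl)benzyl]potassium | COc1ccc(C[K])cc1C(C)C | intermediate (not isolated)
10 | allylpotassium adduct of 9 and 4 (new chain cis to CH2K) | COc1ccc(CC/C=C(\C[K])CCC=C(C)C)cc1C(C)C | intermediate (not isolated)
11 | 4-[(3E)-4,8-dimethylnona-3,7-dien-1-yl]-1-methoxy-2-(propan-2-yl)benzene | COc1ccc(CC/C=C(\C)CCC=C(C)C)cc1C(C)C | intermediate
12 | (+)-ferruginol methyl ether (4bS,8aS; 5α-H, 10β-CH3) | COc1cc2c(cc1C(C)C)CC[C@H]1C(C)(C)CCC[C@]21C | intermediate
13 | 6,7-dehydroferruginol methyl ether (5α-H, 10β-CH3) | COc1cc2c(cc1C(C)C)C=C[C@H]1C(C)(C)CCC[C@]21C | intermediate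
14 | 9-(dimethoxymethyl)-3-methoxy-4b,8,8-trimethyl-2-(propan-2-yl)-4b,5,6,7,8,8a-hexahydro-9H-fluorene (4b-CH3 β, 8a-H α, acetal α) | COc1cc2c(cc1C(C)C)[C@H](C(OC)OC)[C@H]1C(C)(C)CCC[C@]21C | intermediate
15 | 9-(dimethoxymethyl)-4b,8,8-trimethyl-2-(propan-2-yl)-4b,5,6,7,8,8a-hexahydro-9H-fluoren-3-ol (same configuration) | Oc1cc2c(cc1C(C)C)[C@H](C(OC)OC)[C@H]1C(C)(C)CCC[C@]21C | intermediate
16 | 11,12-o-quinone acetal | O=C1C(=O)C2=C(C=C1C(C)C)[C@H](C(OC)OC)[C@H]1C(C)(C)CCC[C@]21C | intermediate (not isolated)
17 | 14-(pentafluorophenylthio)-11,12-catechol acetal | Oc1c(O)c2c(c(Sc3c(F)c(F)c(F)c(F)c3F)c1C(C)C)[C@H](C(OC)OC)[C@H]1C(C)(C)CCC[C@]21C | intermediate (not isolated)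
18 | 14-(pentafluorophenylthio)-11,12-o-quinone acetal | O=C1C(=O)C2=C(C(Sc3c(F)c(F)c(F)c(F)c3F)=C1C(C)C)[C@H](C(OC)OC)[C@H]1C(C)(C)CCC[C@]21C | intermediate (not isolated)
19 | 12-hydroxy-11,14-quinone dimethyl acetal | CC(C)C1=C(O)C(=O)C2=C(C1=O)[C@H](C(OC)OC)[C@H]1C(C)(C)CCC[C@]21C | intermediate (not isolated)
20 | 3-hydroxy-4b,8,8-trimethyl-1,4-dioxo-2-(propan-2-yl)-4,4b,5,6,7,8,8a,9-octahydro-1H-fluorene-9-carbaldehyde (4b-CH3 β, 8a-H α, 9-CHO α) | CC(C)C1=C(O)C(=O)C2=C(C1=O)[C@H](C=O)[C@H]1C(C)(C)CCC[C@]21C | intermediate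
21 | CNP0239256.1 (myrcene adduct; new C8–CH2 and C9–CH2 bonds α, 5α-H, 10β-CH3, 6α-CHO) | CC(C)=CCCC1=CC[C@@]23C(=O)C(C(C)C)=C(O)C(=O)[C@]2(C1)[C@@]1(C)CCCC(C)(C)[C@@H]1[C@H]3C=O | target

**Step count**
Total: 10 steps. Longest linear sequence: 9 steps (5 → 7 → 8 → 11 → 12 → 13 → 14 → 15 → 20 → 21; steps 2–10).

**Three steps most likely to fail**

Step 4 (proposed new hydrobenzylation). Risks are telomerisation of myrcene, attack at the wrong diene terminus, erosion of E geometry and base-induced isomerisation of myrcene. The fallback uses only known chemistry and sets out from 4. Lithium-amide-catalysed addition of diethylamine (Et2NH, cat. n-BuLi, 50 °C) gives N,N-diethylgeranylamine F1. Ethyl chloroformate (toluene, 0 °C → rt) converts it into geranyl chloride F2. Compound 8 is then metalated stoichiometrically (n-BuLi/KOt-Bu/TMP(H), THF, −78 °C) to 9 and alkylated with F2, which returns to the route at 11.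

Step 7 (ring contraction). The reaction class is established for simple 1,2-dihydronaphthalenes but not on this fused, hindered styrene. Risks are trans-6,7-dimethoxylation without migration, hydride shift to the 6-ketone ketal, and iodination of the electron-rich arene. The fallback sets out from 12 and contracts the ring by a Wolff rearrangement. CrO3/AcOH benzylic oxidation gives sugiol methyl ether F3. LiHMDS/CF3CO2CH2CF3 gives the 6-trifluoroacetyl ketone F4, and MsN3/Et3N gives the 6-diazo-7-ketone F5. Photolysis in MeOH gives the ring-contracted methyl ester F6 (equilibrated to the α-ester with NaOMe). DIBAL-H at −78 °C gives the aldehyde F7, and HC(OMe)3/PPTS/MeOH returns to the route at 14.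

Step 10 (Diels–Alder). The orientation is the main uncertainty: the chelation rationale is a prediction, and if the lanthanide binds the O11/O12 site instead, the opposite regioisomer is expected. β-Face addition, slow conversion at the tetrasubstituted alkene and enolisation of the sensitive aldehyde 20 are further risks. The fallback sets out from 20. TMSCHN2/MeOH gives the 12-O-methyl quinone F8. BF3·OEt2 with 4 (CH2Cl2, −78 °C) then binds the vinylogous-ester carbonyl at C14 as a monodentate acid; this is the documented way to reverse orientation in methoxyquinone Diels–Alder reactions, and it gives the adduct methyl ether F9. LiCl in DMF at 80 °C cleaves the vinylogous methyl ester and returns to the route at 21.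

**Further compounds**
F1 | step 4 | N,N-diethylgeranylamine | CCN(CC)C/C=C(\C)CCC=C(C)C
F2 | step 4 | geranyl chloride | ClC/C=C(\C)CCC=C(C)C
F3 | step 7 | sugiol methyl ether (12-methoxyabieta-8,11,13-trien-7-one) | COc1cc2c(cc1C(C)C)C(=O)C[C@H]1C(C)(C)CCC[C@]21C
F4 | step 7 | 6-(trifluoroacetyl)sugiol methyl ether | COc1cc2c(cc1C(C)C)C(=O)C(C(=O)C(F)(F)F)[C@H]1C(C)(C)CCC[C@]21C
F5 | step 7 | 6-diazosugiol methyl ether | COc1cc2c(cc1C(C)C)C(=O)C(=[N+]=[N-])[C@H]1C(C)(C)CCC[C@]21C
F6 | step 7 | methyl 3-methoxy-4b,8,8-trimethyl-2-(propan-2-yl)-4b,5,6,7,8,8a-hexahydro-9H-fluorene-9-carboxylate (9α) | COc1cc2c(cc1C(C)C)[C@H](C(=O)OC)[C@H]1C(C)(C)CCC[C@]21C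
F7 | step 7 | 3-methoxy-4b,8,8-trimethyl-2-(propan-2-yl)-4b,5,6,7,8,8a-hexahydro-9H-fluorene-9-carbaldehyde (9α) | COc1cc2c(cc1C(C)C)[C@H](C=O)[C@H]1C(C)(C)CCC[C@]21C
F8 | step 10 | 12-O-methyl ether of 20 | CC(C)C1=C(OC)C(=O)C2=C(C1=O)[C@H](C=O)[C@H]1C(C)(C)CCC[C@]21C
F9 | step 10 | 12-O-methyl ether of 21 | CC(C)=CCCC1=CC[C@@]23C(=O)C(C(C)C)=C(OC)C(=O)[C@]2(C1)[C@@]1(C)CCCC(C)(C)[C@@H]1[C@H]3C=O
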